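## Retrosynthetic overview

1. The E,E,E-triene is cut at its central diene single bond: Suzuki–Miyaura coupling of an (S)-configured tetronic acid vinyl iodide with a bis-furyl dienyl MIDA boronate.
2. The vinyl iodide's only stereocentre (C5, S) comes from a chiral Brønsted acid-catalysed enantioselective protonation of an achiral 2,4-bis(silyloxy)furan. That furan is made from the racemic C5-allylation product of 3-methyltetronic acid dianion with an (E)-3-iodo-2-methylallyl electrophile (from propargyl alcohol by carboalumination).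
3. The dienyl boronate comes from hydrozirconation of a methyl alkyne and Negishi coupling with a bromovinyl MIDA boronate. The alkyne comes from Negishi alkylation of 4-bromo-2-(furan-3-ylmethyl)furan, itself from 3-furyllithium and 4-bromofuran-2-carbaldehyde with ionic deoxygenation.
4. No ring is built: ring A (butenolide), ring B (2,4-disubstituted furan) and ring C (3-furyl) are all bought intact.

Assumption: 3-methyltetronic acid, 5-bromopent-2-yne and trans-2-bromovinylboronic acid MIDA ester are treated as catalogue chemicals; the catalyst antipode that gives 5S in step 3 cannot be predicted and is fixed in a first small-scale run, with the configuration confirmed on the iodine-containing product.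

## Route

**Step 1**
Reactants: 1 prop-2-yn-1-ol (propargyl alcohol)
Product: 2 (2E)-3-iodo-2-methylprop-2-en-1-ol
Conditions: AlMe3 (3 equiv), Cp2ZrCl2 (0.25 equiv), CH2Cl2, 0 °C → rt, 18 h; then I2, THF, −30 → 0 °C; aq. K2CO3 work-up
Reagents that add atoms: trimethylaluminium C[Al](C)C; iodine II
Why: Negishi zirconocene-catalysed carboalumination adds CH3 and Al syn across the terminal alkyne with CH3 on the internal carbon, and iodinolysis of the alkenyl–Al bond with retention gives the E iodide (I trans to CH2OH), a routine building block.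

**Step 2**
Reactants: 2 (2E)-3-iodo-2-methylprop-2-en-1-ol; 3 4-hydroxy-3-methylfuran-2(5H)-one (3-methyltetronic acid)
Product: 6 rac-4-hydroxy-5-[(2E)-3-iodo-2-methylprop-2-en-1-yl]-3-methylfuran-2(5H)-one, via allylic mesylate 4 (not isolated), via tetronate dianion 5 (not isolated)
Conditions: 2, NaH, THF, 0 °C, then MsCl (0.98 equiv), −20 °C; separately 3, LiN(i-Pr)2 (2.15 equiv), THF/DMPU, −78 → −40 °C; solution of 4 added at −78 °C, then → −20 °C; 1 M HCl
Reagents that add atoms: none
Why: Weiler-type dianion alkylation, in which the second deprotonation of the cyclic β-keto ester enolate occurs at C5 and this most basic carbon displaces the primary allylic mesylate by SN2 (SN2′ would have to attack the iodine-bearing carbon), giving the C5-allylated acid as a racemate whose configuration is set only in step 3.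

**Step 3**
Reactants: 6 rac-4-hydroxy-5-[(2E)-3-iodo-2-methylprop-2-en-1-yl]-3-methylfuran-2(5H)-one
Product: 9 (5S)-4-hydroxy-5-[(2E)-3-iodo-2-methylprop-2-en-1-yl]-3-methylfuran-2(5H)-one, via bis-silyloxyfuran 7 (not isolated), via O-silyl butenolide 8 (not isolated)
Conditions: TBSOTf (2.2 equiv), Et3N (2.5 equiv), CH2Cl2, 0 °C; pentane, filtration through neutral alumina under argon, evaporation; then chiral IDPi Brønsted acid (BINOL-derived imidodiphosphorimidate, 3,3′-aryl = 3,5-(CF3)2C6H3, N-triflyl, antipode giving 5S; 2 mol %), MeOH (1.1 equiv, syringe pump), toluene, −78 °C; then 1 M HCl, THF, 0 °C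
Reagents that add atoms: none
Why: Proposed new method: a catalytic asymmetric γ-protonation of an aromatic 2,4-bis(silyloxy)furan, in which double silylation erases the racemic centre of 6 to give achiral 7, the confined chiral acid transfers H+ to C5 inside a tight ion pair (C5 is favoured over C3 because it leads to the fully conjugated silyloxocarbenium ion and because C3 is buried between two OTBS groups), MeOH removes the silyl group and regenerates the acid, and hydrolysis of 8 gives (S)-9; the closest known reaction type is the chiral Brønsted acid-catalysed enantioselective protonation of bis-silyl ketene acetals used to deracemise α-branched carboxylic acids, here moved from the α-carbon of an acyclic ketene acetal to the vinylogous carbon of a silyloxyfuran.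

**Step 4**
Reactants: 10 3-bromofuran; 11 4-bromofuran-2-carbaldehyde
Product: 14 4-bromo-2-(furan-3-ylmethyl)furan, via furan-3-yllithium 12 (not isolated), via lithium carbinolate 13 (not isolated)
Conditions: 10, n-BuLi, Et2O, −78 °C; 11, −78 °C; then Et3SiH (3 equiv), CF3CO2H (8 equiv), CH2Cl2, −78 → 0 °C
Reagents that add atoms: none
Why: Bromine–lithium exchange at −78 °C gives 3-furyllithium, which adds to the aldehyde faster than it exchanges with the ring bromide, and the bis-furyl carbinol is reduced in the same pot by ionic hydrogenation (furyl-stabilised cation from CF3CO2H, hydride from Et3SiH), the 4-bromo substituent tempering the acid sensitivity of ring B.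

**Step 5**
Reactants: 14 4-bromo-2-(furan-3-ylmethyl)furan; 15 5-bromopent-2-yne
Product: 17 2-(furan-3-ylmethyl)-4-(pent-3-yn-1-yl)furan, via pent-3-ynylzinc bromide 16 (not isolated)
Conditions: 15, Zn dust, LiCl, THF, 50 °C; then 14, Pd(OAc)2 (2 mol %), SPhos (4 mol %), THF, 50 °C
Reagents that add atoms: none
Why: LiCl-promoted zinc insertion into the primary bromide followed by Negishi sp3–sp2 cross-coupling with a palladium/biarylphosphine catalyst, which handles electron-rich 3-bromofurans and suppresses β-hydride elimination, while the internal alkyne and both furans are inert.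

**Step 6**
Reactants: 17 2-(furan-3-ylmethyl)-4-(pent-3-yn-1-yl)furan; 18 2-[(E)-2-bromoethenyl]-6-methyl-1,3,6,2-dioxazaborocane-4,8-dione (trans-2-bromovinylboronic acid MIDA ester)
Product: 21 2-[(1E,3E)-6-[5-(furan-3-ylmethyl)furan-3-yl]-3-methylhexa-1,3-dien-1-yl]-6-methyl-1,3,6,2-dioxazaborocane-4,8-dione, via alkenylzirconocene chloride 19 (not isolated), via alkenylzinc chloride 20 (not isolated)
Conditions: Cp2Zr(H)Cl (1.2 equiv), THF, 50 °C; ZnCl2 (1.2 equiv), 0 °C; 18 (1.3 equiv), Pd(PPh3)4 (5 mol %), THF/DMF, rt → 40 °C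
Reagents that add atoms: none
Why: Hydrozirconation is a syn addition that, after equilibration at 50 °C, places Zr on the less hindered CH3-bearing alkyne carbon (about 9:1 or better expected, minor isomer removed by crystallisation of 21), and zinc transmetalation/Negishi coupling proceeds with retention at both alkenyl carbons to give the 1E,3E diene while the sp3-hybridised MIDA boron is untouched under anhydrous conditions.

**Step 7**
Reactants: 21 the dienyl MIDA boronate; 9 (5S)-4-hydroxy-5-[(2E)-3-iodo-2-methylprop-2-en-1-yl]-3-methylfuran-2(5H)-one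
Product: 23 (5S)-5-[(2E,4E,6E)-9-[5-(furan-3-ylmethyl)furan-3-yl]-2,6-dimethylnona-2,4,6-trien-1-yl]-4-hydroxy-3-methylfuran-2(5H)-one (CNP0176158.1), via dienylboronic acid 22 (not isolated)
Conditions: 21 (1.2 equiv), Pd(OAc)2 (5 mol %), XPhos (10 mol %), 1 M aq. NaOH (5 equiv), THF, 23 °C, argon, dark; acidify to pH 3–4 (aq. NaH2PO4)
Reagents that add atoms: none
Why: Aqueous NaOH releases the boronic acid from the MIDA cage and Suzuki–Miyaura alkenyl–alkenyl coupling joins the two E alkenes with retention to give the E,E,E triene, with no new stereocentre and no epimerisation at C5 because ring A is present as its tetronate enolate, whose C5–H is not acidic.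

## Compound list

1 | prop-2-yn-1-ol | C#CCO | starting material
2 | (2E)-3-iodo-2-methylprop-2-en-1-ol | OC/C(C)=C/I | intermediate
3 | 4-hydroxy-3-methylfuran-2(5H)-one (3-methyltetronic acid) | CC1=C(O)COC1=O | starting material
4 | (2E)-3-iodo-2-methylprop-2-en-1-yl methanesulfonate | CS(=O)(=O)OC/C(C)=C/I | intermediate
5 | dilithium C5,O4-dianion of 3-methyltetronic acid | [Li+].[Li+].CC1=C([O-])[CH-]OC1=O | intermediate
6 | rac-4-hydroxy-5-[(2E)-3-iodo-2-methylprop-2-en-1-yl]-3-methylfuran-2(5H)-one | CC1=C(O)C(C/C(C)=C/I)OC1=O | intermediate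
7 | 2,4-bis(tert-butyldimethylsilyloxy)-5-[(2E)-3-iodo-2-methylprop-2-en-1-yl]-3-methylfuran (achiral) | Cc1c(O[Si](C)(C)C(C)(C)C)oc(C/C(C)=C/I)c1O[Si](C)(C)C(C)(C)C | intermediate
8 | (5S)-4-(tert-butyldimethylsilyloxy)-5-[(2E)-3-iodo-2-methylprop-2-en-1-yl]-3-methylfuran-2(5H)-one | CC1=C(O[Si](C)(C)C(C)(C)C)[C@H](C/C(C)=C/I)OC1=O | intermediate
9 | (5S)-4-hydroxy-5-[(2E)-3-iodo-2-methylprop-2-en-1-yl]-3-methylfuran-2(5H)-one | CC1=C(O)[C@H](C/C(C)=C/I)OC1=O | intermediate
10 | 3-bromofuran | Brc1ccoc1 | starting material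
11 | 4-bromofuran-2-carbaldehyde | O=Cc1cc(Br)co1 | starting material
12 | furan-3-yllithium | [Li]c1ccoc1 | intermediate
13 | lithium (4-bromofuran-2-yl)(furan-3-yl)methanolate (racemic) | [Li+].[O-]C(c1ccoc1)c1cc(Br)co1 | intermediate
14 | 4-bromo-2-(furan-3-ylmethyl)furan | Brc1coc(Cc2ccoc2)c1 | intermediate
15 | 5-bromopent-2-yne | CC#CCCBr | starting material
16 | pent-3-yn-1-ylzinc bromide | CC#CCC[Zn]Br | intermediate
17 | 2-(furan-3-ylmethyl)-4-(pent-3-yn-1-yl)furan | CC#CCCc1coc(Cc2ccoc2)c1 | intermediate
18 | 2-[(E)-2-bromoethenyl]-6-methyl-1,3,6,2-dioxazaborocane-4,8-dione | C[N+]12CC(=O)O[B-]1(/C=C/Br)OC(=O)C2 | starting material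
19 | chloro[(2E)-5-[5-(furan-3-ylmethyl)furan-3-yl]pent-2-en-2-yl]zirconocene | C/C(=C\CCc1coc(Cc2ccoc2)c1)[Zr](Cl)(C1C=CC=C1)C1C=CC=C1 | intermediate
20 | [(2E)-5-[5-(furan-3-ylmethyl)furan-3-yl]pent-2-en-2-yl]zinc chloride | C/C(=C\CCc1coc(Cc2ccoc2)c1)[Zn]Cl | intermediate
21 | 2-[(1E,3E)-6-[5-(furan-3-ylmethyl)furan-3-yl]-3-methylhexa-1,3-dien-1-yl]-6-methyl-1,3,6,2-dioxazaborocane-4,8-dione | C[N+]12CC(=O)O[B-]1(/C=C/C(C)=C/CCc1coc(Cc3ccoc3)c1)OC(=O)C2 | intermediate
22 | [(1E,3E)-6-[5-(furan-3-ylmethyl)furan-3-yl]-3-methylhexa-1,3-dien-1-yl]boronic acid | OB(O)/C=C/C(C)=C/CCc1coc(Cc2ccoc2)c1 | intermediate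
23 | (5S)-5-[(2E,4E,6E)-9-[5-(furan-3-ylmethyl)furan-3-yl]-2,6-dimethylnona-2,4,6-trien-1-yl]-4-hydroxy-3-methylfuran-2(5H)-one | CC1=C(O)[C@H](C/C(C)=C/C=C/C(C)=C/CCc2coc(Cc3ccoc3)c2)OC1=O | target

## Step count and risks

Total: 7 steps (isolated products 2, 6, 9, 14, 17, 21, 23). Longest linear sequence: 4 steps (1 → 2 → 3 → 7, or 4 → 5 → 6 → 7).

Steps most likely to fail:

1. **Step 3 (the new enantioselective protonation).** Risks are competing protonation at C3 (which returns racemic material after hydrolysis), uncatalysed protonation of 7 by MeOH, catalyst poisoning by residual Et3N, and an unpredictable level and sense of induction. The fallback uses known chemistry, sets out from racemic 6 and comes back at 9. Acid 6 is resolved by crystallising its diastereomeric salt with the enantiomer of 1-phenylethylamine (or an alkaloid) that crystallises with the 5S acid, namely 1-phenylethan-1-aminium (5S)-5-[(2E)-3-iodo-2-methylprop-2-en-1-yl]-3-methyl-2-oxo-2,5-dihydrofuran-4-olate F1. Treating F1 with 1 M HCl releases 9. The acid in the mother liquor is racemised through its dianion (LiN(i-Pr)2, then aqueous acid) and returned to 6.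

2. **Step 6 (hydrozirconation/Negishi coupling).** Risks are incomplete regio-equilibration of the alkenylzirconium, reduction of 18 by residual Zr–H, and poor solubility of 18. The fallback sets out from 14 and comes back at 23, building the E-trisubstituted alkene by allylic oxidation instead of hydrometalation. Kumada coupling of 14 with (4-methylpent-3-en-1-yl)magnesium bromide (from commercial 5-bromo-2-methylpent-2-ene) and NiCl2(dppp) gives 2-(furan-3-ylmethyl)-4-(4-methylpent-3-en-1-yl)furan F2. E-selective allylic oxidation (SeO2, t-BuOOH, CH2Cl2, then MnO2) gives (2E)-5-[5-(furan-3-ylmethyl)furan-3-yl]-2-methylpent-2-enal F3. Boron-Wittig olefination with CH2(Bpin)2 and lithium 2,2,6,6-tetramethylpiperidide gives 2-[(1E,3E)-6-[5-(furan-3-ylmethyl)furan-3-yl]-3-methylhexa-1,3-dien-1-yl]-4,4,5,5-tetramethyl-1,3,2-dioxaborolane F4. F4 is coupled with 9 under the conditions of step 7 to give 23.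

3. **Step 7 (Suzuki coupling on the free tetronic acid).** Risks are protodeboronation of 22, sequestration of palladium by the tetronate, and isomerisation or decomposition of the triene in aqueous base. The fallback sets out from 17 and comes back at 23 by a non-aqueous Stille sequence. Hydrozirconation of 17 (Cp2Zr(H)Cl, THF, 50 °C) and iodinolysis (I2) give 2-(furan-3-ylmethyl)-4-[(3E)-4-iodopent-3-en-1-yl]furan F5. Mono-Stille coupling with excess (E)-1,2-bis(tributylstannyl)ethene and PdCl2(MeCN)2 in DMF gives tributyl[(1E,3E)-6-[5-(furan-3-ylmethyl)furan-3-yl]-3-methylhexa-1,3-dien-1-yl]stannane F6. F6 is coupled with 9 using Pd(PPh3)4, CuI and CsF in DMF at rt to give 23.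

## Further compounds

F1 | step 3 | 1-phenylethan-1-aminium (5S)-5-[(2E)-3-iodo-2-methylprop-2-en-1-yl]-3-methyl-2-oxo-2,5-dihydrofuran-4-olate (one diastereomer; the SMILES omits the configuration of the amine) | CC1=C([O-])[C@H](C/C(C)=C/I)OC1=O.CC([NH3+])c1ccccc1
F2 | step 6 | 2-(furan-3-ylmethyl)-4-(4-methylpent-3-en-1-yl)furan | CC(C)=CCCc1coc(Cc2ccoc2)c1
F3 | step 6 | (2E)-5-[5-(furan-3-ylmethyl)furan-3-yl]-2-methylpent-2-enal | O=C/C(C)=C/CCc1coc(Cc2ccoc2)c1
F4 | step 6 | 2-[(1E,3E)-6-[5-(furan-3-ylmethyl)furan-3-yl]-3-methylhexa-1,3-dien-1-yl]-4,4,5,5-tetramethyl-1,3,2-dioxaborolane | CC1(C)OB(/C=C/C(C)=C/CCc2coc(Cc3ccoc3)c2)OC1(C)C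
F5 | step 7 | 2-(furan-3-ylmethyl)-4-[(3E)-4-iodopent-3-en-1-yl]furan | C/C(I)=C\CCc1coc(Cc2ccoc2)c1
F6 | step 7 | tributyl[(1E,3E)-6-[5-(furan-3-ylmethyl)furan-3-yl]-3-methylhexa-1,3-dien-1-yl]stannane | CCCC[Sn](CCCC)(CCCC)/C=C/C(C)=C/CCc1coc(Cc2ccoc2)c1
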